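All runs stem from a simulated flask from invented constants, noise included.

The question is how much of the charge in Tuesday's flask is target at 6.0 h, and which option then adds most.

| flask | starting material | temperature | remark | time |
|---|---|---|---|---|
| Tuesday's | 2 M | 100 °C | the very flask that is asked about, followed so far |  |
| Wednesday's | 2 M | 85 °C | run made earlier |  |
| flask | 2.0 M | 100 °C |  | 6.0 h |

- Tuesday's (time / min: target / %, starting material / %): 20.0: 53.7, 3.7; 60.0: 56.4, 1.8; 90.0: 59.7, 2.5; 150: 64.4, 2.3; 240: 68.5, 2.7; 300: 71.8, 2.6
- Wednesday's (time / min: target / %, starting material / %): 40.0: 61.9, 1.0; 120: 62.9, 1.9; 180: 63.4, 2.3; 300: 64.9, 1.2; 480: 66.0, 0.5; 600: 66.0, 1.0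

(scatter of a reading: 0.5 percentage points)

- noon: at 6.0 h raise the temperature by 20 K, then wait 3.0 h
- midnight: change nothing and wait 3.0 h more
- summer: at 6.0 h take out 90 % of the target then present, then wait 3.0 h

- percentages count the starting material that a species holds: one target counts as two
- target taken out counts as made

1. target, in percent of the starting material first charged, at 6.0 h
2. the option that brings most further target ("none" if no option brings more than 2 percentage points) (noon / midnight / summer / none)
3. target present, with what was taken out counted in, in percent of the starting material first charged, after midnight
4. target present, with what was taken out counted in, in percent of the starting material first charged, after summer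

In Tuesday's flask target keeps climbing while starting material, read as a share of the remainder r, the fraction of the charge not yet target, gives 7.99 % at the first reading and 9.22 % at the last. Two extreme flasks solve in the head, both drawn through the readings at 60.0 min and 300 min. If the pace goes with r, r decays exponentially at 0.00182 min⁻¹, and target reaches 81.8 % after midnight. If the pace goes with r squared, as when two of starting material make each target, the reciprocal of r rises on a straight line at 0.00522 min⁻¹. I carry this drain constant, the rise of the reciprocal of r per unit time.

The late pace of 6.42 × 10⁻⁴ min⁻¹ leans towards the second. Scaled linearly from 2.6 % starting material to the whole charge, it makes at most 49.4 % by 20.0 min, less than the 53.7 % read, but a scatter of 0.5 percentage points on that small reading of starting material keeps this a leaning and no proof. Scaled by the square, it gives a time constant of 1.05 min, shorter than the time of the first reading. So I place the flask between the lines, at the square end: 74.1 % now and 79.2 % after midnight. Target does not enter this line, so in my reckoning summer equals midnight. Wednesday's drain constant reads 5.12 × 10⁻⁴ min⁻¹, so as a reading the 15.0 K between the two runs multiplied it by about 10.2. The larger step of 20 K at that factor already gives 92.6 % at noon, so I choose noon.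

The forecast gives 75 % at 6.0 h, noon as the best option, 82 % after midnight and 82.5 % after summer, holding that “Removing target should therefore barely matter”. Its midnight stands 2.8 points above mine.

The flask gives 73.9 % at 6.0 h. The best option is noon, adding 21 points, against 5 points for midnight and 5 points for summer, and both of those end at 78.8 %.

    starting material ⇌ dormant form (K = 12.0, k = 0.00570 s⁻¹, Ea = 102 kJ mol⁻¹, ΔH = −58.0 kJ mol⁻¹)
    2 starting material → target (k = 0.00380 L mol⁻¹ s⁻¹, Ea = 64.0 kJ mol⁻¹)
    (constants at 100 °C)

In this flask starting material and dormant form relax towards each other, by that step alone, with a half-life of 1.87 min, far shorter than the 4.65 h of the slowest mode of the whole flask at 6.0 h. At that time the dormant form, the resting state, holds 24.2 % and starting material 1.93 %. Carried from 73.9 %, the drain constant gives 79.0 % after midnight and 85.0 % at 15 h. A flask of the same charge and temperature, read at 15 h, holds 84.7 % target.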